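**Plan**

- Oxolane numbering: O1, C2 (4-hydroxyphenyl), C3 (2,4-dihydroxybenzoyl), C4 (CH(OH)aryl), C5 (2,4-dihydroxyphenyl). The enabling feature is that the adjacent ring carbons C3 and C4 each carry an (R)-aryl carbinol carbon (C2 in the ring, the exocyclic CHOH) and a carbonyl-level carbon (the ketone carbon, C5). These are two syn-aldol units sharing the C3–C4 bond, i.e. a 2,3-bis(α-hydroxybenzyl)succinate.
- Cuts, in retrosynthetic order: the two resorcinol aryl–C bonds (to the ketone carbon and to C5) and the C5–H bond, back to a cis-fused dilactone; then C2–C3 and C4–C(carbinol) by a twofold aldol; then the two N-acyl bonds of a succinyl bis-imide.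
- Forward: bis-imide, twofold boron aldol (chain joined, no ring), crosswise double lactonisation (both five-membered rings at once; the O1–C2–C3–C4–C5 ring is the one that survives), aryl Grignard addition and silane reduction at C5, aryllithium opening of the other lactone to the ketone, deprotection.
- Stereochemistry: C2, C3, C4 and the carbinol carbon (all R) come from the two (R)-4-benzyl-oxazolidinone-controlled syn aldols; C5 (R) comes from hydride delivery to the convex face of the bicyclic oxocarbenium ion.
- All six phenols travel as allyl ethers and are freed last with Pd(PPh3)4 and morpholine, because the p-hydroxybenzylic alcohol of the target would not tolerate acid.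

Key step: step 2

Assumption: a γ-hydroxy aryl ketone and its cyclic hemiketal interconvert without touching any stereocentre. Compound 13 is written as the hemiketal that is reduced in step 6; 16 and 17 are written as the open keto alcohol in which the target is specified.

**Route**

Step 1
Reactants: 1 succinyl chloride; 2 (R)-4-benzyl-2-oxazolidinone (2 equiv)
Product: 4 1,4-bis[(R)-4-benzyl-2-oxooxazolidin-3-yl]butane-1,4-dione, via lithium (R)-4-benzyl-2-oxazolidinon-3-ide 3 (not isolated)
Conditions: 2, n-BuLi (2.0 equiv), THF, −78 °C; then 1 (1.0 equiv), −78 to 0 °C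
Reagents that add atoms: none
Why: N-acylation of a lithiated oxazolidinone by an acid chloride is the standard entry to Evans imides and should run at both ends of the diacid chloride without touching the auxiliary stereocentre.

Step 2
Reactants: 4 1,4-bis[(R)-4-benzyl-2-oxooxazolidin-3-yl]butane-1,4-dione; 5 4-(allyloxy)benzaldehyde (2.6 equiv)
Product: 8 bis-syn-aldol diol 1,4-bis[(R)-4-benzyl-2-oxooxazolidin-3-yl]-(2R,3R)-2,3-bis[(R)-[4-(allyloxy)phenyl](hydroxy)methyl]butane-1,4-dione, via bis(dibutylboron) Z,Z-dienolate 6 (not isolated), via bis(dibutylboron) aldolate 7 (not isolated)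
Conditions: Bu2BOTf (2.4 equiv), iPr2NEt (2.8 equiv), CH2Cl2, −78 to 0 °C; then 5, −78 to −20 °C; pH 7 phosphate buffer, MeOH, 30% H2O2, 0 °C
Reagents that add atoms: none
Why: Proposed new method: Bu2BOTf and iPr2NEt should enolise both imides of 4 in turn (complexation of each carbonyl, then deprotonation of its methylene) to the Z,Z-bis(boron enolate) 6, a 1,4-bis(boryloxy)buta-1,3-diene in which each inner carbon is the nucleophilic α-carbon of one enolate; each enolate then adds to aldehyde 5 through a closed Zimmerman–Traxler chair with the aryl group equatorial, forming the C2–C3 and C4–carbinol bonds of the target (oxolane numbering). The closest known reaction is the Evans boron syn-aldol of N-acyl oxazolidinones, established singly on succinate half-imides on the way to paraconic acids, and vicinal succinate bis-enolates are known to add twice to aldehydes as lithium dianions of succinic diamides or as bis-silyl derivatives; running both boron aldols on one bis-imide is the new element. No ring closes: while the second imide is still an enolate the first aldolate has no acyl acceptor within reach, so Stobbe-type lactonisation cannot cut in before the second C–C bond is made, and the cold buffered peroxide work-up should release the open diol 8. The four new stereocentres (both α-carbons and both carbinol carbons, all R) arise as two syn pairs: the syn relation follows from the Z-enolate geometry in the chair, and the absolute sense from the (R)-benzyl group of each auxiliary, which blocks one enolate face in the dipole-opposed conformer. The step needs the same facial sense in both additions; reagent control by two identical auxiliaries is expected to override the bias of the aldolate centre formed first and so deliver the C2-symmetric isomer.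

Step 3
Reactants: 8 bis-syn-aldol diol
Product: 9 (3R,3aR,6R,6aR)-3,6-bis[4-(allyloxy)phenyl]tetrahydrofuro[3,4-c]furan-1,4-dione (cis-fused dilactone, both aryl groups exo)
Conditions: Et3N (1 equiv), DMAP (0.1 equiv), CH2Cl2, rt
Reagents that add atoms: none
Why: Acyl transfer from an N-acyl oxazolidinone to a γ-hydroxyl (5-exo-trig lactonisation with release of the auxiliary) is well known; each hydroxyl can reach only the distal imide carbonyl, so closure is necessarily crosswise and cis-fused, and no stereocentre is touched, the two α-carbons becoming the locked ring-fusion carbons.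

Step 4
Reactants: 10 4-bromoresorcinol
Product: 11 2,4-bis(allyloxy)-1-bromobenzene
Conditions: allyl bromide (2.4 equiv), K2CO3 (3 equiv), acetone, reflux
Reagents that add atoms: allyl bromide, C=CCBr
Why: Williamson etherification of both phenols; the allyl ethers should survive Grignard formation, bromine–lithium exchange at −78 °C and BF3·OEt2 in the cold, and can be removed later under neutral conditions.

Step 5
Reactants: 9 cis-fused dilactone (1.3 equiv); 11 2,4-bis(allyloxy)-1-bromobenzene (1.0 equiv)
Product: 13 lactol–lactone (3R,3aR,4S,6R,6aR)-3,6-bis[4-(allyloxy)phenyl]-4-[2,4-bis(allyloxy)phenyl]-4-hydroxytetrahydrofuro[3,4-c]furan-1-one, via 2,4-bis(allyloxy)phenylmagnesium bromide 12 (not isolated)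
Conditions: 11, Mg turnings (activated with I2), THF, 40 °C; the Grignard solution added slowly to 9, THF, −40 to −20 °C; sat. aq NH4Cl at −20 °C
Reagents that add atoms: none
Why: Magnesium insertion into the aryl bromide followed by 1,2-addition of the aryl Grignard reagent to a γ-lactone carbonyl should stop at the magnesium hemiketalate in the cold, as in C-aryl glycoside synthesis from sugar lactones; the Grignard reagent is preferred to the aryllithium here because it is less basic, so deprotonation at a ring-fusion carbon with β-elimination of the neighbouring lactone carboxylate should not compete, the two lactones of 9 are homotopic so only one mono-adduct can form, inverse addition to an excess of recoverable 9 keeps the nucleophile limiting and so limits double addition, and the hemiketal configuration (drawn as the exo-aryl anomer) is of no consequence.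

Step 6
Reactants: 13 lactol–lactone
Product: 14 oxolane–lactone (3R,3aS,4R,6R,6aR)-3,6-bis[4-(allyloxy)phenyl]-4-[2,4-bis(allyloxy)phenyl]tetrahydrofuro[3,4-c]furan-1-one (new aryl group endo, the other two exo)
Conditions: Et3SiH (3 equiv), BF3·OEt2 (2 equiv), CH2Cl2, −78 to −40 °C; Et3N then aq NaHCO3 at −40 °C
Reagents that add atoms: none
Why: Silane reduction of a cyclic hemiketal (ionic hydrogenation, the usual route from aryl lactols to 2-aryl oxolanes): BF3·OEt2 ionises 13 to the aryl-stabilised bicyclic oxocarbenium ion and Et3SiH delivers hydride to its convex face, cis to the ring-fusion hydrogens, which puts the aryl group on the concave face and sets C5 of the target as (R); the lactone, the benzylic ethers and the allyl ethers should hold at low temperature.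

Step 7
Reactants: 14 oxolane–lactone; 11 2,4-bis(allyloxy)-1-bromobenzene (1.3 equiv)
Product: 16 [2,4-bis(allyloxy)phenyl][(2R,3R,4R,5R)-2-[4-(allyloxy)phenyl]-5-[2,4-bis(allyloxy)phenyl]-4-[(R)-[4-(allyloxy)phenyl](hydroxy)methyl]oxolan-3-yl]methanone, via 2,4-bis(allyloxy)phenyllithium 15 (not isolated)
Conditions: 11, n-BuLi (1.25 equiv), THF, −78 °C; then 14, THF, −78 °C; sat. aq NH4Cl
Reagents that add atoms: none
Why: Bromine–lithium exchange and addition of the aryllithium to the remaining γ-lactone at −78 °C give, after protonation, the lactol–hydroxy ketone pair; the more reactive lithium reagent is used for this more hindered lactone because the nucleophile is now in excess and the lithium hemiketalate persists at −78 °C, which together with the ortho-substituted aryl group guards against a second addition, and ring opening frees the (R)-carbinol on C4 and creates the aryl ketone on C3 without touching a stereocentre.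

Step 8
Reactants: 16 hexa-allyl ether of the target
Product: 17 (2,4-dihydroxyphenyl)[(2R,3R,4R,5R)-5-(2,4-dihydroxyphenyl)-4-[(R)-hydroxy(4-hydroxyphenyl)methyl]-2-(4-hydroxyphenyl)oxolan-3-yl]methanone (CNP0244141.1)
Conditions: Pd(PPh3)4 (10 mol %), morpholine (12 equiv), degassed THF, rt
Reagents that add atoms: none
Why: Tsuji–Trost-type deallylation: zerovalent palladium ionises each of the six aryl allyl ethers to a π-allyl complex and a phenoxide and morpholine takes up the allyl group; under these neutral, non-reducing conditions the p-hydroxybenzylic alcohol, the two benzylic ether bonds and the centre α to the ketone should be left alone.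

**Compound list**

1 | succinyl chloride | O=C(Cl)CCC(=O)Cl | starting material
2 | (R)-4-benzyl-2-oxazolidinone | O=C1N[C@H](Cc2ccccc2)CO1 | starting material
3 | lithium (R)-4-benzyl-2-oxazolidinon-3-ide (formed in the flask, not isolated) | [Li]N1[C@H](Cc2ccccc2)COC1=O | intermediate
4 | 1,4-bis[(R)-4-benzyl-2-oxooxazolidin-3-yl]butane-1,4-dione (succinyl bis-imide) | O=C(CCC(=O)N1[C@H](Cc2ccccc2)COC1=O)N1[C@H](Cc2ccccc2)COC1=O | intermediate
5 | 4-(allyloxy)benzaldehyde | O=Cc1ccc(OCC=C)cc1 | starting material
6 | bis(dibutylboron) Z,Z-dienolate of 4 (formed in the flask, not isolated) | CCCCB(CCCC)O/C(N1[C@H](Cc2ccccc2)COC1=O)=C\C=C(/OB(CCCC)CCCC)N1[C@H](Cc2ccccc2)COC1=O | intermediate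
7 | bis(dibutylboron) aldolate of 8 (formed in the flask, not isolated) | O=C(N1[C@H](Cc2ccccc2)COC1=O)[C@@H]([C@@H](OB(CCCC)CCCC)c1ccc(OCC=C)cc1)[C@H]([C@@H](OB(CCCC)CCCC)c1ccc(OCC=C)cc1)C(=O)N1[C@H](Cc2ccccc2)COC1=O | intermediate
8 | C2-symmetric bis-syn-aldol diol, 1,4-bis[(R)-4-benzyl-2-oxooxazolidin-3-yl]-(2R,3R)-2,3-bis[(R)-[4-(allyloxy)phenyl](hydroxy)methyl]butane-1,4-dione | O=C(N1[C@H](Cc2ccccc2)COC1=O)[C@@H]([C@@H](O)c1ccc(OCC=C)cc1)[C@H]([C@@H](O)c1ccc(OCC=C)cc1)C(=O)N1[C@H](Cc2ccccc2)COC1=O | intermediate
9 | (3R,3aR,6R,6aR)-3,6-bis[4-(allyloxy)phenyl]tetrahydrofuro[3,4-c]furan-1,4-dione (cis-fused dilactone, aryl groups exo) | O=C1[C@@H]2[C@H]([C@@H](O1)c1ccc(OCC=C)cc1)C(=O)O[C@H]2c1ccc(OCC=C)cc1 | intermediate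
10 | 4-bromoresorcinol | Oc1ccc(Br)c(O)c1 | starting material
11 | 2,4-bis(allyloxy)-1-bromobenzene | C=CCOc1ccc(Br)c(OCC=C)c1 | intermediate
12 | 2,4-bis(allyloxy)phenylmagnesium bromide (formed in the flask, not isolated) | Br[Mg]c1ccc(OCC=C)cc1OCC=C | intermediate
13 | lactol–lactone, (3R,3aR,4S,6R,6aR)-3,6-bis[4-(allyloxy)phenyl]-4-[2,4-bis(allyloxy)phenyl]-4-hydroxytetrahydrofuro[3,4-c]furan-1-one (exo-aryl anomer drawn) | O=C1[C@@H]2[C@H]([C@@H](O1)c1ccc(OCC=C)cc1)[C@@](O)(c1ccc(OCC=C)cc1OCC=C)O[C@H]2c1ccc(OCC=C)cc1 | intermediate
14 | oxolane–lactone, (3R,3aS,4R,6R,6aR)-3,6-bis[4-(allyloxy)phenyl]-4-[2,4-bis(allyloxy)phenyl]tetrahydrofuro[3,4-c]furan-1-one (4-aryl endo) | O=C1[C@@H]2[C@H]([C@@H](O1)c1ccc(OCC=C)cc1)[C@H](c1ccc(OCC=C)cc1OCC=C)O[C@H]2c1ccc(OCC=C)cc1 | intermediate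
15 | 2,4-bis(allyloxy)phenyllithium (formed in the flask, not isolated) | [Li]c1ccc(OCC=C)cc1OCC=C | intermediate
16 | hexa-allyl ether of the target, [2,4-bis(allyloxy)phenyl][(2R,3R,4R,5R)-2-[4-(allyloxy)phenyl]-5-[2,4-bis(allyloxy)phenyl]-4-[(R)-[4-(allyloxy)phenyl](hydroxy)methyl]oxolan-3-yl]methanone | O=C(c1ccc(OCC=C)cc1OCC=C)[C@@H]1[C@H]([C@@H](O)c2ccc(OCC=C)cc2)[C@H](c2ccc(OCC=C)cc2OCC=C)O[C@H]1c1ccc(OCC=C)cc1 | intermediate
17 | (2,4-dihydroxyphenyl)[(2R,3R,4R,5R)-5-(2,4-dihydroxyphenyl)-4-[(R)-hydroxy(4-hydroxyphenyl)methyl]-2-(4-hydroxyphenyl)oxolan-3-yl]methanone (CNP0244141.1) | O=C(c1ccc(O)cc1O)[C@@H]1[C@H]([C@@H](O)c2ccc(O)cc2)[C@H](c2ccc(O)cc2O)O[C@H]1c1ccc(O)cc1 | target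

**Step count and risks**

Total: 8 steps. Longest linear sequence: 7 steps (steps 1, 2, 3, 5, 6, 7, 8).

Step 2 (the proposed new method). The second enolisation may stop short, reagent control may weaken in the second addition once one aldolate centre is in place, or an aldolate oxygen may transfer to the distal imide before work-up (which would only anticipate step 3). The fallback uses single Evans aldols only and sets out from 4. One equivalent of Bu2BOTf and iPr2NEt followed by one equivalent of 5 should give the mono-syn-aldol F1, whose hydroxyl is capped at once (TESOTf, 2,6-lutidine, −78 °C) to give the triethylsilyl ether F2, so that it cannot lactonise. A second standard boron aldol at the remaining methylene imide (the α-branched imide is shielded from enolisation by allylic strain) should give the mono-silylated bis-aldol F3. HF·pyridine in THF then removes the silyl group and the route is rejoined at 8.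

Step 5. The two lactone carbonyls are equivalent and the first addition does not deactivate the second, so the Grignard reagent may partition statistically between unreacted dilactone, mono-adduct and bis-adduct. The fallback sets out from 9 and removes the partition by adding the aryl group to both carbonyls. For this, 2.5 equivalents of aryllithium 15 (from 11 and n-BuLi, as in step 7) at −78 °C, where the lithium hemiketalates persist, should give the C2-symmetric bis-adduct F4 (a bis-lactol, written as its open diketo-diol tautomer). One equivalent of Et3SiH with BF3·OEt2 at −78 °C is then expected to reduce a single hemiketal, because a second hydride delivery would have to force another aryl group onto the concave face already occupied by the first. The product is 16 in its lactol form, so the route is rejoined at 16 and steps 6 and 7 are bypassed.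

Step 6. The Lewis acid may ionise the benzylic C–O bonds, either the newly formed 2,4-dialkoxybenzylic ether or the p-alkoxybenzylic lactone. This would lead to epimerisation of the endo aryl group or to reductive ring opening by the silane. The fallback sets out from 13 and replaces the cationic hydride transfer by a radical one. Thiophenol with catalytic camphorsulfonic acid in CH2Cl2 should convert the lactol into the S-phenyl mixed thioketal F5 (either epimer serves). Bu3SnH and AIBN in toluene at 80 °C then cleave the C–S bond, and the benzylic α-oxy radical should take hydrogen from the tin hydride on the convex face. The stannane is kept concentrated so that hydrogen transfer outruns cyclisation of the radical onto the neighbouring allyl ether. This gives 14 without a Lewis acid meeting the product; radical desulfurisation of mixed O,S-ketals to cyclic ethers is established chemistry.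

**Further compounds**

F1 | step 2 | mono-syn-aldol of 4, 1,4-bis[(R)-4-benzyl-2-oxooxazolidin-3-yl]-(2R)-2-[(R)-[4-(allyloxy)phenyl](hydroxy)methyl]butane-1,4-dione | O=C(N1[C@H](Cc2ccccc2)COC1=O)[C@@H]([C@@H](O)c1ccc(OCC=C)cc1)CC(=O)N1[C@H](Cc2ccccc2)COC1=O
F2 | step 2 | triethylsilyl ether of F1 | O=C(N1[C@H](Cc2ccccc2)COC1=O)[C@@H]([C@@H](O[Si](CC)(CC)CC)c1ccc(OCC=C)cc1)CC(=O)N1[C@H](Cc2ccccc2)COC1=O
F3 | step 2 | mono-triethylsilyl ether of bis-aldol 8 | O=C(N1[C@H](Cc2ccccc2)COC1=O)[C@@H]([C@@H](O[Si](CC)(CC)CC)c1ccc(OCC=C)cc1)[C@H]([C@@H](O)c1ccc(OCC=C)cc1)C(=O)N1[C@H](Cc2ccccc2)COC1=O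
F4 | step 5 | C2-symmetric twofold aryl adduct of 9, (2R,3R)-1,4-bis[2,4-bis(allyloxy)phenyl]-2,3-bis[(R)-[4-(allyloxy)phenyl](hydroxy)methyl]butane-1,4-dione (open tautomer of the bis-lactol) | O=C(c1ccc(OCC=C)cc1OCC=C)[C@@H]([C@@H](O)c1ccc(OCC=C)cc1)[C@H]([C@@H](O)c1ccc(OCC=C)cc1)C(=O)c1ccc(OCC=C)cc1OCC=C
F5 | step 6 | S-phenyl mixed thioketal of 13 (phenylthio group exo as drawn) | O=C1[C@@H]2[C@H]([C@@H](O1)c1ccc(OCC=C)cc1)[C@](Sc1ccccc1)(c1ccc(OCC=C)cc1OCC=C)O[C@H]2c1ccc(OCC=C)cc1
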